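The teal run held its single product near 26.7% from 1.50 min on, while its substrate kept falling, so I divided one amount by the other.

| flask | substrate | partner | remark | time |
|---|---|---|---|---|
| teal | 0.070 M | 1.5 equiv | run made earlier |  |
| violet | 0.11 M | 1.5 equiv | run made earlier |  |
| red | 0.050 M | 2.2 equiv | run made earlier |  |
| flask | 0.050 M | 1.50 equiv |  | 6.0 min |

- teal (time / min: substrate / %, single product / %): 0.667: 26.0, 24.7; 1.50: 6.6, 26.7; 3.00: 0.5, 26.0; 5.00: 0, 26.0
- violet (time / min: substrate / %, single product / %): 1.33: 1.5, 26.2; 2.50: 0, 24.1; 4.00: 0.2, 23.9; 5.00: 0.4, 24.3
- red (time / min: substrate / %, single product / %): 0.667: 24.5, 27.5; 1.50: 6.0, 28.8; 3.00: 0.7, 27.9; 5.00: 0.1, 26.0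

(scatter of a reading: 0.5 percentage points)

* how much substrate there is at 6.0 min, in percent of the substrate charged
* how much single product there is at 6.0 min, in percent of the substrate charged
* how much other mono adduct there is at 6.0 min, in percent of the substrate charged
* how much double product there is at 6.0 min, in percent of the substrate charged

- the earlier runs were read with a standard deviation of 0.5 percentage points
- a reading or a percentage of single product counts all its forms, free or not

Teal's last reading gave 26.0%. This is the share, single product held per substrate lost, a net selectivity. The share still moved with the clock: teal's first reading gave 33.4% and its last 26.0%. So I set the runs side by side by their late readings.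

I bracketed the flask's share. From above, red's first reading gave 36.4%, and each later red reading gave less. From below, violet, the most concentrated run, ended at 24.4%.

Teal was more dilute than violet and ended higher. The flask is more dilute still, so I raised the floor to teal's share. I lowered the ceiling to red's 28.1% at 3.00 min, the flask's concentration. That step was judgement, since red had more partner. Red's substrate read 0.1% at 5.00 min, so I expected little substrate in the flask at the asked time and took the share as roughly the flask's percentage of single product. The readings showed neither other mono adduct nor double product, so I bracketed neither.

The forecast gave 0.1%, 27%, 25% and 47.9%, noting “Dilution seems to favour single product slightly”.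

The flask gave 0.878%, 25.8%, 15.4% and 13.4%.

    substrate + partner → single product + by-product (k = 0.180 /M/s)
    substrate + partner → other mono adduct + by-product (k = 0.140 /M/s)
    partner + single product → double product + by-product (k = 0.0620 /M/s)
    partner + other mono adduct → double product + by-product (k = 0.160 /M/s)
    crystals ⇌ single product, rate k5*(cs5 - [single product]) while solid is left; crystals form when [single product] > cs5 (solubility = 40.0 mM, k = 1.80 /s)
    partner → decomposed reagent (k = 0.0100 /s)
    substrate + by-product → side product (k = 0.750 /M/s)

The flask's share was 26.0%, at the floor of my bracket. The flask had nearly come to rest. At 60.0 min, ten times the time, its share was 25.7%, its substrate 0%, its other mono adduct 15.3% and its double product 13.6%. A more dilute neighbour flask, at 0.020 M, held a share of 27.9% at 6.00 min, with 21.4% of its substrate left.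

(The earlier runs and the new flask are simulated on assumed constants; scatter was added.)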